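Assumption: the SMILES is read as the all-trans (2R,3S,4S,5R) isomer; locants O1 and C2–C5 are those of the oxolane ring of the target 11, and primed locants are those of the arenes.

## Analysis of the target

- Target 11 has a single oxolane ring (O1, C2–C5). C2 and C5 carry 4-hydroxy-3,5-dimethoxyphenyl (syringyl) groups; C3 and C4 carry hydroxymethyl groups.
- The four contiguous stereocentres are 2R,3S,4S,5R. Every vicinal pair (C2/C3, C3/C4, C4/C5) is trans and the aryl groups are trans across O1. A C2 axis therefore runs through O1 and the midpoint of the C3–C4 bond, leaving only two independent centres (C2 ≡ C5, C3 ≡ C4).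
- The all-trans array is the thermodynamically preferred one for a 2,3,4,5-tetrasubstituted oxolane. C2 and C5 are benzylic ether carbons para to a phenol, so they ionise reversibly under acid (p-quinone methide character) and can be equilibrated; C3 and C4 cannot.
- Sensitive groups are the two electron-rich 2,6-dimethoxyphenols (oxidation, electrophilic attack at C2'/C6'), the benzylic C2–O1 and C5–O1 bonds (acid, hydrogenolysis), and the two primary hydroxyls. In acid the hydroxyls can capture a C2/C5 cation and divert the skeleton to the isomeric furofuran-type connectivity.
- The constitution is simple, a dimer of an aryl–C3 unit joined at C3–C4. The difficulty is (i) absolute control of C3/C4 when that bond joins two identical halves, which is a like/unlike problem as well as an enantiomer problem, and (ii) closing O1 between C2 and C5 and not between a benzylic carbon and a hydroxymethyl oxygen.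
- The feature the route exploits: C3 and C4 each lie between a benzylic oxygenated carbon (C2/C5) and a carboxyl-derived carbon (the CH2OH carbons). At the aryl ketone/ester oxidation level each becomes the methine of a β-keto ester and is stereolabile. All 22 skeletal carbons can thus be held in a constitutionally symmetric, stereochemically mobile dimer, and the C2 axis lets one catalyst treat both halves alike.

## Retrosynthetic reasoning

**11 ⇒ 10.** The two hydroxymethyl groups on C3/C4 are traced back to methyl esters; no skeletal bond is cut. This comes last because free primary hydroxyls would compete with the benzylic oxygen for a C2/C5 cation in any acid step, whereas ester carbons cannot. The forward reaction is a hydride reduction of two esters that must leave the benzylic ether and all four centres alone. In the diester 10 these centres are (2R,3R,4R,5R), which is the spatial arrangement of 11; only the priorities change.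

**10 ⇒ 7.** The O1–C5 bond (equivalently O1–C2) is cut. The oxygen left on each benzylic carbon is re-attached to the carboxyl carbon of the other half, giving the cis-fused, C2-symmetric dilactone 7 (3R,3aR,6R,6aR). The cut is made at C–O and not at C–C because it turns the flexible oxolane into a rigid, crystalline bicycle whose four centres map one to one onto those of 10 and whose benzylic oxygens are masked as esters. In the forward sense, acidic alcoholysis must remove the phenol acetals (8), open both lactones (9), and let one benzylic carbon ionise so that the benzylic oxygen of the other half closes O1. C3a/C6a of 7 are untouched and dictate the all-trans outcome, which 7 already has.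

**7 ⇒ 5.** The two lactone C–O bonds and the two C–H bonds at C3 and C6 are cut, leading to the bis(β-keto ester) 5. This is the strategic cut: 5 has no ring and no centre that needs control, because its two methines epimerise freely, while 7 has two rings and four defined centres. The forward reaction is a twofold dynamic kinetic asymmetric transfer hydrogenation. The catalyst must fix both carbinol centres and must select one epimer at the adjacent methine in the first reduction. Lactonisation through the keto lactone 6 and the cis-fusion requirement of the bicycle then relay that choice to the fourth centre.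

**5 ⇒ 3.** The central C2–C3 bond of the butanedioate (the future C3–C4 of 11) is cut on the symmetry axis, giving two molecules of the β-keto ester 3. They are joined by oxidative enolate coupling by way of the α-iodide 4. The like/unlike problem that burdens every other construction of this bond does not arise, since both new centres are mobile in 5.

**3 ⇒ 2 ⇒ 1.** The ester carbon of 3 is removed (crossed Claisen C-methoxycarbonylation of the methyl ketone 2). The methoxymethyl acetal of 2 is traced to the commercial phenol 1. The acetal is chosen because it is cleaved in the same acid step that converts 7 into 10.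

## Alternatives that were turned down

Alternative 1: The textbook route, biomimetic oxidative 8–8' coupling, which disconnects C3–C4 together with both C–O1 bonds.
- Forward key step: a one-electron oxidant converts methyl sinapate A1 into its phenoxyl radical. Two radicals couple at the β-carbons to the bis(quinone methide) A2, and hydration with 5-exo closure gives the constitution of 10 in one flask.
- Turned down because the radical–radical coupling has no element that controls absolute configuration and little that controls like/unlike pairing. 10 could only arise as a racemate, accompanied by the C3/C4-cis series.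
- A2 also partitions between hydration, tautomerisation and Friedel–Crafts closure onto C2' (aryldihydronaphthalenes).
- An asymmetric version needs a stoichiometric chiral auxiliary on both acyl groups, whose attachment and removal would take more steps than steps 1–3 of the chosen route.

Alternative 2: A [3+2] cycloaddition of a carbonyl ylide to a fumarate, which disconnects C2–C3 and C4–C5.
- Forward key step: C–C cleavage of the cis-diaryloxirane A3 gives the ylide, which is trapped by dimethyl fumarate A4 under a chiral Lewis acid. This would build the whole ring and all four centres convergently.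
- Turned down because an oxirane without acceptor groups opens to the ylide only photochemically or at very high temperature. Under those conditions an oxirane flanked by two electron-rich arenes undergoes 1,2-shift to carbonyl compounds.
- The ylide geometries interconvert, so the C2/C5 relationship is not secured, and face selection on A4 would have to be imposed by a catalyst against an uncatalysed background.
- A3 itself needs about four steps.

Alternative 3: Strain release from a cyclobutane, which disconnects both C–O1 bonds and traces the C2···C5 relationship back to a σ-bond.
- The precursor is the cyclobutane A5, the head-to-head [2+2] photodimer of an ester of the A1 type.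
- Forward key step: two-electron oxidation of the bis-phenol A5 would cleave the strained bond between the two aryl-bearing carbons and give A2 as a single like-configured enantiomer. Hydration would then close the oxolane with C2/C5 set thermodynamically.
- This is the most attractive of the three, since only the two ester-bearing centres of A5 would have to be set.
- Turned down because the oxidative scission has to beat benzylic C–H loss and cycloreversion to two alkenes, and has no precedent as an oxygen insertion.
- Enantioselective head-to-head photodimerisation is established only for cinnamoyl derivatives with special activating groups, which would have to be installed and exchanged. Two unproven steps in series and a longer sequence compare badly with one catalytic reduction of a known type.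

Key step: step 4

## Route

Step 1
Reactants: 1 1-(4-hydroxy-3,5-dimethoxyphenyl)ethan-1-one (acetosyringone)
Product: 2 1-[3,5-dimethoxy-4-(methoxymethoxy)phenyl]ethan-1-one
Conditions: MOMCl (1.5 equiv), iPr2NEt (2 equiv), CH2Cl2, 0 °C to rt
Reagents that add atoms: chloromethyl methyl ether, COCCl
Why: Williamson-type O-alkylation of the phenol with the α-chloro ether; the acetal should survive the bases, the iodine and the formate buffer of steps 2–4 and is cleaved by the same methanolic acid that triggers step 5, so protection costs one step only.

Step 2
Reactants: 2 1-[3,5-dimethoxy-4-(methoxymethoxy)phenyl]ethan-1-one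
Product: 3 methyl 3-[3,5-dimethoxy-4-(methoxymethoxy)phenyl]-3-oxopropanoate
Conditions: NaH (2.5 equiv), (MeO)2CO (5 equiv), THF, reflux; AcOH quench
Reagents that add atoms: dimethyl carbonate, COC(=O)OC
Why: Crossed Claisen condensation of the ketone enolate with the non-enolisable carbonate; deprotonation of the β-keto ester by the second equivalent of NaH makes it irreversible.

Step 3
Reactants: 3 methyl 3-[3,5-dimethoxy-4-(methoxymethoxy)phenyl]-3-oxopropanoate (two molecules)
Product: 5 dimethyl 2,3-bis[3,5-dimethoxy-4-(methoxymethoxy)benzoyl]butanedioate (rac/meso mixture), via iodo keto ester 4 (not isolated)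
Conditions: NaH (1.05 equiv), THF, 0 °C; then I2 (0.5 equiv), THF, 0 °C to rt
Reagents that add atoms: none
Why: Oxidative enolate dimerisation: half of the sodium enolate is iodinated to 4, which is displaced (SN2) by the remaining enolate to form the central C–C bond, the future C3–C4 of 11; the rac/meso composition of 5 is irrelevant because both new methines are β-dicarbonyl C–H centres that epimerise freely.

Step 4
Reactants: 5 dimethyl 2,3-bis[3,5-dimethoxy-4-(methoxymethoxy)benzoyl]butanedioate
Product: 7 (3R,3aR,6R,6aR)-3,6-bis[3,5-dimethoxy-4-(methoxymethoxy)phenyl]tetrahydro-1H,3H-furo[3,4-c]furan-1,4-dione, via keto lactone 6 (not isolated)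
Conditions: RuCl[(R,R)-TsDPEN](p-cymene) (4 mol %), HCO2H/Et3N (5:2), DMF, 40 °C; crystallisation
Reagents that add atoms: none
Why: In the amine/formic acid buffer both methines of 5 epimerise continuously through the enols, while the ruthenium hydride formed from formate delivers H–/H+ to an aryl ketone through the six-membered outer-sphere transition state of the Noyori–Ikariya transfer hydrogenation. The closest known reaction type is the dynamic kinetic asymmetric transfer hydrogenation of α-substituted aryl β-keto esters, including cases in which the new hydroxyl lactonises in the flask; here it runs twice on one molecule. The carbinol centres C3 and C6 are set by the catalyst: the CH–π contact between the aryl ketone and the η6-arene fixes the hydride face, and the (R,R)-ligand should give R as it does for simple aryl ketones. C3a is set in the first reduction by selection of the epimer that leads to the syn β-hydroxy ester, the preference expected for an α-carbon-substituted aroylacetate, which corresponds to R. Each lactone then closes by 5-exo-trig addition of the benzylic hydroxyl to the ester carbonyl of the other half with loss of methanol; the first closure gives 6 with aryl and ester trans. In 6 the methine between ketone and lactone carbonyl is still labile, the second reduction is again catalyst-controlled (R), and only the epimer that makes the bicycle cis-fused can close the second ring, so C6a is relayed from C3a and the exo,exo-dilactone is the sink for the second half. The step needs enantioface selection at two ketones, epimer selection in the first reduction, and chemoselectivity against hemiketal and furan formation; these are secured by the aryl ketone/arene contact, the acidity of the methines, the cis-fusion constraint, and the mild buffer. Because two catalyst-controlled events are needed to reach the C2-symmetric product, minor-enantiomer events should end up in diastereomers, from which the sparingly soluble 7 should crystallise.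

Step 5
Reactants: 7 (3R,3aR,6R,6aR)-3,6-bis[3,5-dimethoxy-4-(methoxymethoxy)phenyl]tetrahydro-1H,3H-furo[3,4-c]furan-1,4-dione
Product: 10 dimethyl (2R,3R,4R,5R)-2,5-bis(4-hydroxy-3,5-dimethoxyphenyl)oxolane-3,4-dicarboxylate, via bisphenol dilactone 8 (not isolated), via seco diol diester 9 (not isolated)
Conditions: 1.25 M HCl in MeOH, 0 °C to rt
Reagents that add atoms: methanol, CO
Why: Acid-mediated lactone-to-ether transposition: HCl/MeOH cleaves the aryl acetals (8), methanolysis opens both lactones (9), and a benzylic hydroxyl para to the freed phenol ionises (SN1, p-quinone methide character) and is captured by the other benzylic oxygen in a 5-exo closure of the oxolane. C3/C4 (α to the esters) are untouched, and C2/C5 equilibrate through the same cation to the all-trans ether, which is the configuration 7 already has. The ester carbons cannot compete for the cation the way hydroxymethyl groups would, which is why the reduction is left to step 6.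

Step 6
Reactants: 10 dimethyl (2R,3R,4R,5R)-2,5-bis(4-hydroxy-3,5-dimethoxyphenyl)oxolane-3,4-dicarboxylate
Product: 11 [(2R,3S,4S,5R)-2,5-bis(4-hydroxy-3,5-dimethoxyphenyl)oxolane-3,4-diyl]dimethanol
Conditions: LiAlH4 (6 equiv), THF, 0 °C to rt; aq. potassium sodium tartrate
Reagents that add atoms: none
Why: Hydride reduction of both esters to primary alcohols under basic, non-ionising conditions; the phenols are carried as aluminium phenoxides, the benzylic ether and the four stereocentres are not affected, and the hydroxymethyl groups appear only now, when no acid step follows.

## Compound list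

1 | 1-(4-hydroxy-3,5-dimethoxyphenyl)ethan-1-one (acetosyringone) | CC(=O)c1cc(OC)c(O)c(OC)c1 | starting material
2 | 1-[3,5-dimethoxy-4-(methoxymethoxy)phenyl]ethan-1-one | CC(=O)c1cc(OC)c(OCOC)c(OC)c1 | intermediate
3 | methyl 3-[3,5-dimethoxy-4-(methoxymethoxy)phenyl]-3-oxopropanoate | COC(=O)CC(=O)c1cc(OC)c(OCOC)c(OC)c1 | intermediate
4 | methyl 2-iodo-3-[3,5-dimethoxy-4-(methoxymethoxy)phenyl]-3-oxopropanoate (racemic) | COC(=O)C(I)C(=O)c1cc(OC)c(OCOC)c(OC)c1 | intermediate (not isolated)
5 | dimethyl 2,3-bis[3,5-dimethoxy-4-(methoxymethoxy)benzoyl]butanedioate (rac/meso mixture, stereolabile) | COC(=O)C(C(=O)c1cc(OC)c(OCOC)c(OC)c1)C(C(=O)c1cc(OC)c(OCOC)c(OC)c1)C(=O)OC | intermediate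
6 | methyl (2R,3R)-4-[3,5-dimethoxy-4-(methoxymethoxy)benzoyl]-2-[3,5-dimethoxy-4-(methoxymethoxy)phenyl]-5-oxooxolane-3-carboxylate (C4 epimers, interconverting) | COC(=O)[C@H]1[C@H](c2cc(OC)c(OCOC)c(OC)c2)OC(=O)C1C(=O)c1cc(OC)c(OCOC)c(OC)c1 | intermediate (not isolated)
7 | (3R,3aR,6R,6aR)-3,6-bis[3,5-dimethoxy-4-(methoxymethoxy)phenyl]tetrahydro-1H,3H-furo[3,4-c]furan-1,4-dione | O=C1O[C@@H](c3cc(OC)c(OCOC)c(OC)c3)[C@@H]2C(=O)O[C@@H](c4cc(OC)c(OCOC)c(OC)c4)[C@H]12 | intermediate
8 | (3R,3aR,6R,6aR)-3,6-bis(4-hydroxy-3,5-dimethoxyphenyl)tetrahydro-1H,3H-furo[3,4-c]furan-1,4-dione | O=C1O[C@@H](c3cc(OC)c(O)c(OC)c3)[C@@H]2C(=O)O[C@@H](c4cc(OC)c(O)c(OC)c4)[C@H]12 | intermediate (not isolated)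
9 | dimethyl (2R,3R)-2,3-bis[(R)-hydroxy(4-hydroxy-3,5-dimethoxyphenyl)methyl]butanedioate | COC(=O)[C@@H]([C@@H](O)c1cc(OC)c(O)c(OC)c1)[C@H]([C@@H](O)c1cc(OC)c(O)c(OC)c1)C(=O)OC | intermediate (not isolated)
10 | dimethyl (2R,3R,4R,5R)-2,5-bis(4-hydroxy-3,5-dimethoxyphenyl)oxolane-3,4-dicarboxylate | COc1cc([C@@H]2O[C@@H](c3cc(OC)c(O)c(OC)c3)[C@H](C(=O)OC)[C@H]2C(=O)OC)cc(OC)c1O | intermediate
11 | [(2R,3S,4S,5R)-2,5-bis(4-hydroxy-3,5-dimethoxyphenyl)oxolane-3,4-diyl]dimethanol | COc1cc([C@@H]2O[C@@H](c3cc(OC)c(O)c(OC)c3)[C@H](CO)[C@H]2CO)cc(OC)c1O | target

## Step count and least certain steps

Total step count: 6. Longest linear sequence: 6 (both halves of the C2-symmetric skeleton are carried together from step 3 on).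

**Step 4 (key step).**
- The most likely failure is insufficient selection between the two rapidly interconverting epimers of 5 in the first hydride transfer. A tertiary carbon substituent α to the ketone is less well studied than a simple alkyl group.
- This would erode the configurational purity at C3a/C6a, the only centres that pass through step 5 unconditionally.
- A reversed (anti) preference would invert the sense at these centres relative to the catalyst-fixed carbinol centres. The configuration of crystalline 7 should therefore be established by anomalous-dispersion X-ray analysis before proceeding, and the enantiomeric ligand chosen if needed.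
- Secondary risks are stalling after the first reduction through hemiketalisation of the γ-hydroxy ketone, and acid-induced cyclodehydration towards a furan.
- Fallback, setting out from 5 and returning at 7: reduction without chiral information (NaBH4, MeOH/THF, −20 °C, then AcOH to complete lactonisation) should give the racemic exo,exo-dilactone. This is 7 together with its enantiomer (3S,3aS,6S,6aS)-3,6-bis[3,5-dimethoxy-4-(methoxymethoxy)phenyl]tetrahydro-1H,3H-furo[3,4-c]furan-1,4-dione F1. Preparative chromatography on a chiral stationary phase (supercritical CO2/MeOH) removes F1 and gives 7.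

**Step 5.**
- The most likely failure is irreversible interception of the benzylic cation by C2'/C6' of the other syringyl ring (Friedel–Crafts closure to an aryltetralin).
- Alternatively the material may rest as open-chain benzylic methyl ethers because lactone alcoholysis lags behind ionisation. Both follow from the high stability of the syringyl cation in a medium that keeps regenerating it.
- Fallback, setting out from 7 and returning at 11, in which the lactones are opened irreversibly by hydride before any cation is formed:
  - LiAlH4 (THF, 0 °C) should give the tetraol (2S,3S)-2,3-bis{(R)-[3,5-dimethoxy-4-(methoxymethoxy)phenyl](hydroxy)methyl}butane-1,4-diol F2.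
  - Selective acylation of the primary hydroxyls (PivCl, pyridine, CH2Cl2, −20 °C) gives the bis-pivalate (2S,3S)-2,3-bis{(R)-[3,5-dimethoxy-4-(methoxymethoxy)phenyl](hydroxy)methyl}butane-1,4-diyl bis(2,2-dimethylpropanoate) F3.
  - Brief exposure to 1.25 M HCl in MeOH at 0 °C removes the acetals and closes O1 between the benzylic carbons, the primary oxygens being blocked. The product is [(2R,3S,4S,5R)-2,5-bis(4-hydroxy-3,5-dimethoxyphenyl)oxolane-3,4-diyl]bis(methylene) bis(2,2-dimethylpropanoate) F4.
  - LiAlH4 (THF, 0 °C) removes the pivalates and gives 11 directly.

**Step 3.**
- The most likely failure is over-oxidation. The product 5 is itself C–H acidic and can be iodinated and dehydroiodinated to the tetrasubstituted alkene.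
- O- instead of C-alkylation of the enolate by 4 is a second risk.
- Fallback, setting out from 2 and returning at 5, in which the central bond is made before the ester carbons are introduced:
  - Oxidative coupling of the lithium enolate of 2 (LiN(iPr)2, THF, −78 °C, then CuCl2 in DMF) should give 1,4-bis[3,5-dimethoxy-4-(methoxymethoxy)phenyl]butane-1,4-dione F5.
  - Twofold C-methoxycarbonylation (NaH, dimethyl carbonate, THF, reflux) then gives 5.

## Further compounds

F1 | step 4 | (3S,3aS,6S,6aS)-3,6-bis[3,5-dimethoxy-4-(methoxymethoxy)phenyl]tetrahydro-1H,3H-furo[3,4-c]furan-1,4-dione | O=C1O[C@H](c3cc(OC)c(OCOC)c(OC)c3)[C@H]2C(=O)O[C@H](c4cc(OC)c(OCOC)c(OC)c4)[C@@H]12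
F2 | step 5 | (2S,3S)-2,3-bis{(R)-[3,5-dimethoxy-4-(methoxymethoxy)phenyl](hydroxy)methyl}butane-1,4-diol | OC[C@@H]([C@@H](O)c1cc(OC)c(OCOC)c(OC)c1)[C@H]([C@@H](O)c1cc(OC)c(OCOC)c(OC)c1)CO
F3 | step 5 | (2S,3S)-2,3-bis{(R)-[3,5-dimethoxy-4-(methoxymethoxy)phenyl](hydroxy)methyl}butane-1,4-diyl bis(2,2-dimethylpropanoate) | CC(C)(C)C(=O)OC[C@@H]([C@@H](O)c1cc(OC)c(OCOC)c(OC)c1)[C@H]([C@@H](O)c1cc(OC)c(OCOC)c(OC)c1)COC(=O)C(C)(C)C
F4 | step 5 | [(2R,3S,4S,5R)-2,5-bis(4-hydroxy-3,5-dimethoxyphenyl)oxolane-3,4-diyl]bis(methylene) bis(2,2-dimethylpropanoate) | COc1cc([C@@H]2O[C@@H](c3cc(OC)c(O)c(OC)c3)[C@H](COC(=O)C(C)(C)C)[C@H]2COC(=O)C(C)(C)C)cc(OC)c1O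
F5 | step 3 | 1,4-bis[3,5-dimethoxy-4-(methoxymethoxy)phenyl]butane-1,4-dione | O=C(CCC(=O)c1cc(OC)c(OCOC)c(OC)c1)c1cc(OC)c(OCOC)c(OC)c1
A1 | alternative 1 | methyl (E)-3-(4-hydroxy-3,5-dimethoxyphenyl)prop-2-enoate (methyl sinapate) | COC(=O)/C=C/c1cc(OC)c(O)c(OC)c1
A2 | alternative 1 | dimethyl 2,3-bis[(3,5-dimethoxy-4-oxocyclohexa-2,5-dien-1-ylidene)methyl]butanedioate (rac/meso mixture) | COC(=O)C(C=C1C=C(OC)C(=O)C(OC)=C1)C(C=C1C=C(OC)C(=O)C(OC)=C1)C(=O)OC
A3 | alternative 2 | (2R,3S)-2,3-bis[3,5-dimethoxy-4-(methoxymethoxy)phenyl]oxirane (cis, meso) | COCOc1c(OC)cc(cc1OC)[C@H]1O[C@H]1c1cc(OC)c(OCOC)c(OC)c1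
A4 | alternative 2 | dimethyl (E)-but-2-enedioate (dimethyl fumarate) | COC(=O)/C=C/C(=O)OC
A5 | alternative 3 | dimethyl (1S,2S,3R,4R)-3,4-bis(4-hydroxy-3,5-dimethoxyphenyl)cyclobutane-1,2-dicarboxylate (all-trans) | COc1cc([C@@H]2[C@@H](c3cc(OC)c(O)c(OC)c3)[C@H](C(=O)OC)[C@H]2C(=O)OC)cc(OC)c1O
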